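**Retrosynthetic overview**

1. The strategy rests on the C3(H)Br–C4(CH3)2–C5 triad of the six-membered ring, a secondary bromide beside the quaternary C4. All six ring carbons map onto (S)-carvone: C4 is its methyl-bearing olefin carbon, C3 its olefinic CH, C5 its carbonyl carbon and C1 its isopropenyl-bearing carbon.
2. Target 22 ⇒ allylic alcohol 21 ⇒ allylic chloride 18 (C5–Cl by inversion of a C5 alcohol, primary bromide installed last) ⇒ cis-ene-1,4-diol 16 ⇒ fused butenolide 15, whose lactone ring holds the side-chain carbon cis to C5.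
3. 15 ⇒ bromo ketone 8 by glyoxylate aldol at C6, reduction of the C5 ketone, lactonisation and dehydration.
4. 8 ⇒ tertiary allylic alcohol 7 by a bromonium-triggered 1,2-methyl shift from C5 to C4. 7 ⇒ (S)-carvone 1 by ozonolysis/Criegee rearrangement, acetate-to-TBS exchange and MeLi addition.
5. Ring order: the carbocycle is the carvone ring throughout; the only ring made is the temporary γ-lactone (step 7), opened again in step 9.

Key step: step 5

Remark: ring atoms carry the target numbering throughout (C1 O-bearing, C3 Br-bearing, C4 gem-dimethyl, C5 Cl-bearing, C6 alkylidene carbon). In step 1 the acetyl group of 4 is assumed to derive from the isopropenyl carbons, the methoxy methyl leaving as methyl acetate.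

**Route**

Step 1
Reactants: 1 (S)-carvone
Product: 4 (S)-5-acetoxy-2-methylcyclohex-2-en-1-one, via methoxy hydroperoxide 2 (not isolated), via peroxyacetate 3 (not isolated)
Conditions: O3, CH2Cl2/MeOH, −78 °C; then Ac2O, Et3N, DMAP (cat.), −78 °C to rt
Reagents that add atoms: ozone ([O-][O+]=O); methanol (CO); acetic anhydride (CC(=O)OC(C)=O; its acetyl sits only in intermediate 3)
Why: Ozone should cleave the electron-rich isopropenyl olefin in preference to the enone, methanol traps the carbonyl oxide as 2, and acylation triggers a Criegee rearrangement in which the ring carbon migrates to oxygen with retention, so the (S) centre is carried over unchanged.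

Step 2
Reactants: 4 (S)-5-acetoxy-2-methylcyclohex-2-en-1-one
Product: 5 (S)-5-hydroxy-2-methylcyclohex-2-en-1-one
Conditions: K2CO3 (cat.), MeOH, 0 °C
Reagents that add atoms: none
Why: Base-catalysed transesterification at 0 °C should remove the acetate faster than the β-acyloxy ketone undergoes E1cB elimination, and the stereocentre is not touched.

Step 3
Reactants: 5 (S)-5-hydroxy-2-methylcyclohex-2-en-1-one
Product: 6 (S)-5-(tert-butyldimethylsilyloxy)-2-methylcyclohex-2-en-1-one
Conditions: TBSCl, imidazole, DMF, rt
Reagents that add atoms: tert-butyldimethylsilyl chloride (CC(C)(C)[Si](C)(C)Cl)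
Why: Imidazole-promoted silylation of the secondary alcohol gives an ether that should survive MeLi, NBS, LDA and iBu2AlH; no stereocentre is affected.

Step 4
Reactants: 6 (S)-5-(tert-butyldimethylsilyloxy)-2-methylcyclohex-2-en-1-one
Product: 7 (1S,5S)-5-(tert-butyldimethylsilyloxy)-1,2-dimethylcyclohex-2-en-1-ol
Conditions: MeLi, Et2O, −78 °C; aq. NH4Cl
Reagents that add atoms: methyllithium ([Li]C)
Why: 1,2-Addition of the hard organolithium to the enone carbonyl should occur axially on the half-chair that keeps the silyloxy group pseudoequatorial, that is anti to OTBS, which sets the carbinol centre with OH cis and CH3 trans to OTBS.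

Step 5
Reactants: 7 (1S,5S)-5-(tert-butyldimethylsilyloxy)-1,2-dimethylcyclohex-2-en-1-ol
Product: 8 (3R,5R)-3-bromo-5-(tert-butyldimethylsilyloxy)-2,2-dimethylcyclohexan-1-one
Conditions: NBS (1.05 equiv), 4 Å MS, CH2Cl2, −20 °C to rt, dark
Reagents that add atoms: N-bromosuccinimide (O=C1CCC(=O)N1Br)
Why: NBS should transfer Br+ to the trisubstituted C3=C4 olefin on the face syn to the allylic hydroxyl, giving an unsymmetrical bromonium ion with its charge on tertiary C4; the C5 methyl, pseudoaxial on the opposite face in the half-chair that keeps OTBS equatorial and the smaller OH beside the vinylic methyl, then migrates antiperiplanar to the breaking C4–Br bond and the oxocarbenium ion gives up its proton to succinimide anion. The closest known reaction type is the halonium-induced semipinacol rearrangement of tertiary allylic alcohols to α-quaternary β-halo ketones, here with methyl as the migrating group. No ring is closed: the carvone ring is kept and one C–CH3 bond moves from C5 to C4, which makes the gem-dimethyl carbon and the neopentyl C–Br bond without any substitution at a neopentyl centre. The one new stereocentre, C3, is fixed by the anti relationship between bromine and the migrating methyl, so the trans OTBS/CH3 arrangement from step 4 becomes a cis C1–O/C3–Br pair (3R). The step needs the methyl shift to beat ring contraction by migration of the C5–C6 bond, capture of the bromonium ion by hydroxyl or water and allylic bromination; the ring bond lies close to the olefin plane and is poorly aligned, and exclusion of water, base and light should close the other channels.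

Step 6
Reactants: 8 (3R,5R)-3-bromo-5-(tert-butyldimethylsilyloxy)-2,2-dimethylcyclohexan-1-one; 9 ethyl glyoxylate
Product: 11 ethyl 2-[(4R,6S)-4-bromo-6-(tert-butyldimethylsilyloxy)-3,3-dimethyl-2-oxocyclohexyl]-2-hydroxyacetate (diastereomer mixture), via lithium enolate 10 (not isolated)
Conditions: LDA, THF, −78 °C; then freshly distilled ethyl glyoxylate, −78 °C; aq. NH4Cl
Reagents that add atoms: lithium diisopropylamide (CC(C)N([Li])C(C)C; its lithium sits only in intermediate 10)
Why: Deprotonation can only occur at C6 because C4 is quaternary, and the lithium enolate should add to the very electrophilic aldehyde at −78 °C (directed aldol addition) faster than it expels the β-silyloxy group; the two new centres (C6 and the carbinol) form as a mixture that is erased in step 8.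

Step 7
Reactants: 11 ethyl 2-[(4R,6S)-4-bromo-6-(tert-butyldimethylsilyloxy)-3,3-dimethyl-2-oxocyclohexyl]-2-hydroxyacetate
Product: 13 (4S,6R,7aS)-6-bromo-4-(tert-butyldimethylsilyloxy)-3-hydroxy-7,7-dimethylhexahydro-1-benzofuran-2(3H)-one (mixture at C3 and C3a), via diol ester 12 (not isolated)
Conditions: NaBH4, CeCl3·7H2O, MeOH, −78 to −40 °C; then PPTS (cat.), PhMe, 70 °C
Reagents that add atoms: none
Why: Luche reduction should reduce the hindered ketone at low temperature without touching the α-hydroxy ester, hydride attacking C5 axially from the face opposite the axial C4 methyl to give the equatorial alcohol cis to C1–O and C3–Br, and acid-catalysed lactonisation of the γ-hydroxy ester then closes the five-membered lactone.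

Step 8
Reactants: 13 (4S,6R,7aS)-6-bromo-4-(tert-butyldimethylsilyloxy)-3-hydroxy-7,7-dimethylhexahydro-1-benzofuran-2(3H)-one
Product: 15 (4S,6R,7aS)-6-bromo-4-(tert-butyldimethylsilyloxy)-7,7-dimethyl-5,6,7,7a-tetrahydro-1-benzofuran-2(4H)-one, via α-mesyloxy lactone 14 (not isolated)
Conditions: MsCl, Et3N, CH2Cl2, 0 °C; then DBU, 0 to 40 °C
Reagents that add atoms: methanesulfonyl chloride (CS(=O)(=O)Cl; the mesyl group sits only in intermediate 14)
Why: Mesylation of the α-hydroxy lactone and DBU-mediated E2 loss of methanesulfonic acid across Cα–C6 (the only β-hydrogen) should give the conjugated butenolide from every diastereomer, since the base can epimerise the α-centre and both sp3 centres become sp2; the lactone ring holds the carbonyl carbon cis to C5.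

Step 9
Reactants: 15 (4S,6R,7aS)-6-bromo-4-(tert-butyldimethylsilyloxy)-7,7-dimethyl-5,6,7,7a-tetrahydro-1-benzofuran-2(4H)-one
Product: 16 cis-ene-1,4-diol (C1–OTBS, C3–Br and C5–OH all cis; C6=CH–CH2OH with CH2OH cis to C5)
Conditions: iBu2AlH (4 equiv), CH2Cl2, −78 to 0 °C; aq. potassium sodium tartrate (KNaC4H4O6)
Reagents that add atoms: none
Why: Excess iBu2AlH should reduce the unsaturated lactone through the lactol aluminate and the enal by 1,2-hydride additions only (lactone-to-diol reduction), so the ring-imposed cis geometry is kept, and aluminium alkoxides are too weak as donors to trigger Grob fragmentation across C5–C4–C3–Br.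

Step 10
Reactants: 16 cis-ene-1,4-diol
Product: 17 primary TBDPS ether of 16 (C5–OH free)
Conditions: TBDPSCl (1.1 equiv), imidazole, CH2Cl2, 0 °C
Reagents that add atoms: tert-butyldiphenylsilyl chloride (CC(C)(C)[Si](Cl)(c1ccccc1)c1ccccc1)
Why: The bulky silyl chloride should react only with the unhindered primary allylic hydroxyl and leave the secondary neopentyl C5 hydroxyl free (chemoselective silyl protection).

Step 11
Reactants: 17 primary TBDPS ether of 16
Product: 18 C5 allylic chloride (Cl trans to C1–OTBS and C3–Br; CH2OTBDPS cis to C5)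
Conditions: PPh3, Cl3CC(O)CCl3, CH2Cl2, −20 to 0 °C
Reagents that add atoms: hexachloroacetone (ClC(Cl)(Cl)C(=O)C(Cl)(Cl)Cl)
Why: Appel-type chlorination with PPh3/hexachloroacetone converts secondary allylic alcohols into chlorides by collapse of the alkoxyphosphonium chloride ion pair at the carbinol carbon with inversion and little allylic transposition; here chloride should enter axially, anti to the leaving group, which puts Cl trans to C1–O and C3–Br and relieves the A(1,3) strain with the cis CH2OSi arm.

Step 12
Reactants: 18 C5 allylic chloride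
Product: 19 C1 alcohol (TBS removed; TBDPS, Cl and Br retained)
Conditions: 48% aq. HF, MeCN, 0 °C
Reagents that add atoms: none
Why: Under acidic fluoride conditions a secondary TBS ether is cleaved far faster than a primary TBDPS ether (selective desilylation), and the weakly ionising medium should leave the allylic chloride alone.

Step 13
Reactants: 19 C1 alcohol
Product: 20 C1 acetate (primary TBDPS ether retained)
Conditions: Ac2O, pyridine, DMAP (cat.), CH2Cl2, 0 °C to rt
Reagents that add atoms: acetic anhydride (CC(=O)OC(C)=O)
Why: DMAP-catalysed acyl transfer to the unhindered secondary C1 alcohol proceeds at oxygen and so with retention at C1, while the hindered secondary chloride and neopentyl bromide should not be displaced by pyridine.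

Step 14
Reactants: 20 C1 acetate
Product: 21 primary allylic alcohol (C1–OAc, C3–Br, C5–Cl; CH2OH cis to C5)
Conditions: HF·pyridine, THF/pyridine, 0 °C to rt
Reagents that add atoms: none
Why: Buffered HF·pyridine should remove the primary TBDPS ether (fluoride-mediated desilylation) without acetate cleavage or migration and without the basicity that could eliminate HCl or HBr.

Step 15
Reactants: 21 primary allylic alcohol
Product: 22 (1S,3R,5R)-3-bromo-6-[(Z)-2-bromoethylidene]-5-chloro-4,4-dimethylcyclohexyl acetate (target numbering)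
Conditions: CBr4, PPh3, CH2Cl2, 0 °C
Reagents that add atoms: carbon tetrabromide (BrC(Br)(Br)Br)
Why: Appel bromination of the primary allylic alcohol is an SN2 process at an unhindered carbon that should neither isomerise the trisubstituted olefin nor touch the hindered secondary chloride, and placing it last keeps the labile allylic bromide away from all earlier reagents.

**Compound list**

1 | (S)-carvone | CC(=C)[C@H]1CC=C(C)C(=O)C1 | starting material
2 | (5S)-5-(1-hydroperoxy-1-methoxyethyl)-2-methylcyclohex-2-en-1-one (mixture at the peroxyacetal carbon) | COC(C)(OO)[C@H]1CC=C(C)C(=O)C1 | intermediate (not isolated)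
3 | peroxyacetate of 2 | COC(C)(OOC(C)=O)[C@H]1CC=C(C)C(=O)C1 | intermediate (not isolated)
4 | (S)-5-acetoxy-2-methylcyclohex-2-en-1-one | CC(=O)O[C@H]1CC=C(C)C(=O)C1 | intermediate
5 | (S)-5-hydroxy-2-methylcyclohex-2-en-1-one | O[C@H]1CC=C(C)C(=O)C1 | intermediate
6 | (S)-5-(tert-butyldimethylsilyloxy)-2-methylcyclohex-2-en-1-one | CC(C)(C)[Si](C)(C)O[C@H]1CC=C(C)C(=O)C1 | intermediate
7 | (1S,5S)-5-(tert-butyldimethylsilyloxy)-1,2-dimethylcyclohex-2-en-1-ol (OH cis, CH3 trans to OTBS) | CC(C)(C)[Si](C)(C)O[C@H]1CC=C(C)[C@@](C)(O)C1 | intermediate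
8 | (3R,5R)-3-bromo-5-(tert-butyldimethylsilyloxy)-2,2-dimethylcyclohexan-1-one (Br cis to OTBS) | CC(C)(C)[Si](C)(C)O[C@H]1C[C@@H](Br)C(C)(C)C(=O)C1 | intermediate
9 | ethyl glyoxylate | CCOC(=O)C=O | starting material
10 | lithium enolate of 8 (C5–OLi, C5=C6) | CC(C)(C)[Si](C)(C)O[C@H]1C[C@@H](Br)C(C)(C)C(O[Li])=C1 | intermediate (not isolated)
11 | ethyl 2-[(4R,6S)-4-bromo-6-(tert-butyldimethylsilyloxy)-3,3-dimethyl-2-oxocyclohexyl]-2-hydroxyacetate (mixture at ring C1 and the carbinol) | CC(C)(C)[Si](C)(C)O[C@H]1C[C@@H](Br)C(C)(C)C(=O)C1C(O)C(=O)OCC | intermediate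
12 | diol ester from 11 (ring C5–OH cis to C1–OTBS and C3–Br; mixture at C6 and the side-chain carbinol) | CC(C)(C)[Si](C)(C)O[C@H]1C[C@@H](Br)C(C)(C)[C@@H](O)C1C(O)C(=O)OCC | intermediate (not isolated)
13 | (4S,6R,7aS)-6-bromo-4-(tert-butyldimethylsilyloxy)-3-hydroxy-7,7-dimethylhexahydro-1-benzofuran-2(3H)-one (mixture at C3 and C3a) | CC(C)(C)[Si](C)(C)O[C@H]1C[C@@H](Br)C(C)(C)[C@H]2OC(=O)C(O)C12 | intermediate
14 | methanesulfonate of 13 | CC(C)(C)[Si](C)(C)O[C@H]1C[C@@H](Br)C(C)(C)[C@H]2OC(=O)C(OS(C)(=O)=O)C12 | intermediate (not isolated)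
15 | (4S,6R,7aS)-6-bromo-4-(tert-butyldimethylsilyloxy)-7,7-dimethyl-5,6,7,7a-tetrahydro-1-benzofuran-2(4H)-one | CC(C)(C)[Si](C)(C)O[C@H]1C[C@@H](Br)C(C)(C)[C@H]2OC(=O)C=C12 | intermediate
16 | cis-ene-1,4-diol (C1–OTBS, C3–Br, C5–OH all cis; C6=CH–CH2OH, CH2OH cis to C5) | CC(C)(C)[Si](C)(C)O[C@H]1C[C@@H](Br)C(C)(C)[C@@H](O)/C1=C\CO | intermediate
17 | primary TBDPS ether of 16 | CC(C)(C)[Si](C)(C)O[C@H]1C[C@@H](Br)C(C)(C)[C@@H](O)/C1=C\CO[Si](c1ccccc1)(c1ccccc1)C(C)(C)C | intermediate
18 | C5 allylic chloride (Cl trans to C1–OTBS and C3–Br) | CC(C)(C)[Si](C)(C)O[C@H]1C[C@@H](Br)C(C)(C)[C@H](Cl)/C1=C\CO[Si](c1ccccc1)(c1ccccc1)C(C)(C)C | intermediate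
19 | C1 alcohol from 18 | O[C@H]1C[C@@H](Br)C(C)(C)[C@H](Cl)/C1=C\CO[Si](c1ccccc1)(c1ccccc1)C(C)(C)C | intermediate
20 | C1 acetate from 19 | CC(=O)O[C@H]1C[C@@H](Br)C(C)(C)[C@H](Cl)/C1=C\CO[Si](c1ccccc1)(c1ccccc1)C(C)(C)C | intermediate
21 | primary allylic alcohol (C1–OAc, C3–Br, C5–Cl; CH2OH cis to C5) | CC(=O)O[C@H]1C[C@@H](Br)C(C)(C)[C@H](Cl)/C1=C\CO | intermediate
22 | (1S,3R,5R)-3-bromo-6-[(Z)-2-bromoethylidene]-5-chloro-4,4-dimethylcyclohexyl acetate (target numbering) | CC(=O)O[C@H]1C[C@@H](Br)C(C)(C)[C@H](Cl)/C1=C\CBr | target

**Step count**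

Total steps: 15. Longest linear sequence: 15 steps, from (S)-carvone 1.

**Steps most likely to fail**

Step 5 (key step). The methyl shift may be slower than the other outlets of the bromonium ion, because the anti addition required of it runs through a twist-like rather than a chair-like transition state. Migration of the C5–C6 ring bond (ring contraction) or capture of the ion by the hydroxyl group or by traces of water could then take over. The fallback sets out from enone 6 and comes back at ketone 8, and uses a vinyl group as a methyl surrogate, since its π bond bridges the electron-poor carbon and migrates far more readily. Addition of CH2=CHMgBr/CeCl3 in THF at −78 °C, anti to OTBS as in step 4, should give the vinyl carbinol F1. NBS in CH2Cl2 then triggers the same anti semipinacol shift to the 3-bromo-2-methyl-2-vinyl ketone F2. Ozonolysis (O3, CH2Cl2, −78 °C; Me2S) gives the keto aldehyde F3. TsNHNH2 in EtOH condenses with the aldehyde only, the ketone being flanked by the quaternary carbon, and gives the tosylhydrazone F4. Catecholborane in CHCl3 followed by NaOAc·3H2O at reflux (reductive deoxygenation of a tosylhydrazone) turns CH=N into CH3 and gives 8.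

Step 11. Activation of the C5 hydroxyl is crowded by C4 and by the cis CH2OTBDPS arm, so collapse of the alkoxyphosphonium chloride may be slow. Ionisation to the allyl cation could then deliver chloride to the side-chain terminus (SN2′) or erode the configuration at C5. The fallback sets out from diol 16 and comes back at target 22, and runs the substitution on a substrate with a small, inductively deactivating CH2Cl arm. Excess PPh3/hexachloroacetone in CH2Cl2 should convert both hydroxyls of 16 and give the dichloride F5. Finkelstein exchange with excess LiBr in acetone replaces only the unhindered primary allylic chloride and gives the bromo chloride F6. 48% aq. HF in MeCN removes the TBS group and gives the alcohol F7. Acetylation with Ac2O, iPr2NEt and catalytic DMAP in CH2Cl2 at −20 °C gives 22.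

Step 8. E2 removal of the C6 hydrogen from the α-mesyloxy lactone may be slow compared with deprotonation at the α-carbon and decomposition, and prolonged exposure to DBU could start dehydrobromination at C3. The fallback sets out from hydroxy lactone 13 and comes back at butenolide 15, and replaces the elimination by an oxidation and a reduction. Swern oxidation ((COCl)2, DMSO, Et3N, CH2Cl2, −78 °C) should give the α-keto lactone, which exists as its enol, the 3-hydroxybutenolide F8. Tf2O and 2,6-lutidine in CH2Cl2 at −78 °C give the enol triflate F9. Reduction with Pd(OAc)2, PPh3, HCO2H and Bu3N in DMF at 60 °C (formate reduction of a vinyl triflate) replaces OTf by H and gives 15.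

**Further compounds**

F1 | step 5 | 5-(tert-butyldimethylsilyloxy)-2-methyl-1-vinylcyclohex-2-en-1-ol (OH cis, vinyl trans to OTBS) | CC(C)(C)[Si](C)(C)O[C@H]1CC=C(C)[C@@](C=C)(O)C1
F2 | step 5 | 3-bromo-5-(tert-butyldimethylsilyloxy)-2-methyl-2-vinylcyclohexan-1-one (Br cis to OTBS, vinyl trans to Br) | CC(C)(C)[Si](C)(C)O[C@H]1C[C@@H](Br)[C@](C)(C=C)C(=O)C1
F3 | step 5 | 2-bromo-4-(tert-butyldimethylsilyloxy)-1-methyl-6-oxocyclohexane-1-carbaldehyde (same configuration as F2) | CC(C)(C)[Si](C)(C)O[C@H]1C[C@@H](Br)[C@](C)(C=O)C(=O)C1
F4 | step 5 | tosylhydrazone of aldehyde F3 | CC(C)(C)[Si](C)(C)O[C@H]1C[C@@H](Br)[C@](C)(C=NNS(=O)(=O)c2ccc(C)cc2)C(=O)C1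
F5 | step 11 | dichloride (C1–OTBS, C3–Br, C5–Cl trans to both; C6=CH–CH2Cl with CH2Cl cis to C5) | CC(C)(C)[Si](C)(C)O[C@H]1C[C@@H](Br)C(C)(C)[C@H](Cl)/C1=C\CCl
F6 | step 11 | bromo chloride (as F5 with CH2Br in place of CH2Cl) | CC(C)(C)[Si](C)(C)O[C@H]1C[C@@H](Br)C(C)(C)[C@H](Cl)/C1=C\CBr
F7 | step 11 | C1 alcohol of F6 (deacetyl target) | O[C@H]1C[C@@H](Br)C(C)(C)[C@H](Cl)/C1=C\CBr
F8 | step 8 | (4S,6R,7aS)-6-bromo-4-(tert-butyldimethylsilyloxy)-3-hydroxy-7,7-dimethyl-5,6,7,7a-tetrahydro-1-benzofuran-2(4H)-one (enol of the α-keto lactone) | CC(C)(C)[Si](C)(C)O[C@H]1C[C@@H](Br)C(C)(C)[C@H]2OC(=O)C(O)=C12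
F9 | step 8 | enol triflate of F8 | CC(C)(C)[Si](C)(C)O[C@H]1C[C@@H](Br)C(C)(C)[C@H]2OC(=O)C(OS(=O)(=O)C(F)(F)F)=C12
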